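**Plan**
Cuts, in retrosynthetic order: the six O–CH3 bonds; O1–C2 and C2–C3 of ring C (ring B leaves as a 3,4-dimethoxybenzoyl unit); C8a–O1 and C4a–C4 together (O1, C4, C3 and the 3-oxygen leave as methoxyacetic acid); the CH–aryl bond of the C8 benzyl group.
Enabling feature: in ring A the O1-bearing carbon C8a and the C4-bearing carbon C4a are neighbours, framed by C8 (benzyl) and C5 (oxygen). They can be read as the two ends of an aryne C4a≡C8a that the C5 methoxy group polarises.
Forward order: ring A and the anisyl ring are bought and joined (Grignard addition, ionic reduction). Carbamate-directed silylation and triflation arm C4a/C8a, the acid is inserted, ring C closes last as ring B arrives, and global demethylation ends the route.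
Stereochemistry: the target is achiral. The carbinol and diketone centres that appear on the way are racemic and are erased.

Key step: step 6

Remark: ring A atoms carry their flavone numbers (C4a, C5–C8, C8a) from the start, also in open-chain precursors, and the four starting materials are taken to be catalogue chemicals.

Step 1
Reactants: 1 4-bromoanisole; 2 2-hydroxy-4,6-dimethoxybenzaldehyde
Product: 4 2-[hydroxy(4-methoxyphenyl)methyl]-3,5-dimethoxyphenol (racemic), via 4-methoxyphenylmagnesium bromide 3 (not isolated)
Conditions: 1 (2.5 equiv), Mg, THF, reflux; then 2, THF, 0 °C → rt; pH 7 phosphate buffer; used crude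
Reagents that add atoms: none
Why: Grignard addition to an aldehyde, in which the first equivalent of 3 only deprotonates the phenol, the magnesium phenoxide chelates the carbonyl and a second equivalent adds to give the racemic carbinol, whose stereocentre is removed in step 2.

Step 2
Reactants: 4 2-[hydroxy(4-methoxyphenyl)methyl]-3,5-dimethoxyphenol
Product: 5 3,5-dimethoxy-2-(4-methoxybenzyl)phenol
Conditions: Et3SiH (3 equiv), CF3CO2H, CH2Cl2, −20 → 0 °C
Reagents that add atoms: none
Why: Ionic hydrogenation, in which the benzhydryl cation stabilised by both electron-rich rings forms at once in acid and is intercepted by hydride from the excess silane before it can alkylate another arene.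

Step 3
Reactants: 5 3,5-dimethoxy-2-(4-methoxybenzyl)phenol
Product: 6 3,5-dimethoxy-2-(4-methoxybenzyl)phenyl isopropylcarbamate
Conditions: i-PrNCO, Et3N (cat.), CH2Cl2, rt
Reagents that add atoms: isopropyl isocyanate, CC(C)N=C=O
Why: Base-catalysed addition of a phenol to an isocyanate gives an N-isopropyl carbamate, a strong ortho director that keeps an N–H and can therefore be removed later under mild base.

Step 4
Reactants: 6 3,5-dimethoxy-2-(4-methoxybenzyl)phenyl isopropylcarbamate
Product: 10 3,5-dimethoxy-2-(4-methoxybenzyl)-6-(trimethylsilyl)phenyl isopropylcarbamate, via N-silyl carbamate 7 (not isolated), via aryllithium 8 (not isolated), via doubly silylated carbamate 9 (not isolated)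
Conditions: TBSOTf, TMEDA, Et2O, 0 °C → rt; n-BuLi, TMEDA, −78 °C; TMSCl, −78 °C → rt; cold aq NaHSO4 (brief)
Reagents that add atoms: chlorotrimethylsilane, C[Si](C)(C)Cl
Why: Directed ortho-metalation, in which in-situ N-silylation masks the N–H, n-BuLi/TMEDA removes the only ring proton ortho to the carbamate (further acidified by the adjacent methoxy group), TMSCl traps the aryllithium and the N–Si bond hydrolyses on work-up.

Step 5
Reactants: 10 3,5-dimethoxy-2-(4-methoxybenzyl)-6-(trimethylsilyl)phenyl isopropylcarbamate
Product: 12 3,5-dimethoxy-2-(4-methoxybenzyl)-6-(trimethylsilyl)phenyl trifluoromethanesulfonate, via silylphenol 11 (not isolated)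
Conditions: DBU, Et2NH, MeCN, 40 °C; then PhNTf2, rt
Reagents that add atoms: N-phenylbis(trifluoromethanesulfonimide), O=S(=O)(C(F)(F)F)N(c1ccccc1)S(=O)(=O)C(F)(F)F
Why: E1cB cleavage of the N–H carbamate releases isopropyl isocyanate, which Et2NH scavenges, and the phenoxide is triflated in the same pot, the standard one-pot route to ortho-silylaryl triflates that spares handling of the acid-sensitive silylphenol.

Step 6
Reactants: 12 3,5-dimethoxy-2-(4-methoxybenzyl)-6-(trimethylsilyl)phenyl trifluoromethanesulfonate; 13 methoxyacetic acid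
Product: 15 1-[2-hydroxy-4,6-dimethoxy-3-(4-methoxybenzyl)phenyl]-2-methoxyethan-1-one, via aryne 14 (not isolated)
Conditions: CsF (4 equiv), 13 (1.0 equiv), THF (0.02 M), sealed tube, 125 °C
Reagents that add atoms: none
Why: Fluoride attacks the silicon of 12 and triflate departs in a 1,2-elimination, giving aryne 14 with its triple bond between C4a and C8a. Caesium methoxyacetate then binds through oxygen to C8a, the carbanion left at C4a turns on the neighbouring ester carbonyl, and the benzoxetane-type alkoxide collapses by C–O cleavage to the phenoxide of the ortho-hydroxy ketone, so C8a–O1 and C4a–C4 arise in one operation. The closest known reaction type is the formal insertion of arynes into the C–O bond of carboxylic acids to give ortho-hydroxyaryl ketones, run hot and dilute in THF so that the intramolecular acyl shift outpaces protonation of the aryl anion. No ring persists in the product and no stereocentre is formed. The selectivity needed is regiochemical: the inductively withdrawing C5 methoxy group distorts the aryne so that C8a is the more linear, more electrophilic terminus and the charge develops at C4a beside that oxygen, whereas the C8 benzyl group and the remote C7 methoxy group have only weak influence. The phenoxide of 15 is shielded by the benzyl group and tied to the ketone, so a second arylation should be slow, and because its hydroxyl is O1 while the C5 oxygen stays methylated, the 8-benzyl pattern is fixed before ring C is built.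

Step 7
Reactants: 15 1-[2-hydroxy-4,6-dimethoxy-3-(4-methoxybenzyl)phenyl]-2-methoxyethan-1-one; 16 3,4-dimethoxybenzoyl chloride
Product: 18 2-(3,4-dimethoxyphenyl)-3,5,7-trimethoxy-8-(4-methoxybenzyl)-4H-chromen-4-one, via 1,3-diketone 17 (not isolated)
Conditions: LiN(SiMe3)2 (3.2 equiv), THF, −78 → −10 °C; 16, −78 °C → rt; aq HCl; then AcOH, H2SO4 (cat.), 80 °C
Reagents that add atoms: none
Why: Baker–Venkataraman/Allan–Robinson-type flavone synthesis, in which the lithium phenoxide-enolate of 15 is aroylated at carbon (any O-aroyl ester reaches the same diketone by base-induced acyl transfer) and acid closes ring C by addition of the only free phenol, O1, to the aroyl carbonyl and loss of water, which can give only the 8-benzyl isomer.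

Step 8
Reactants: 18 2-(3,4-dimethoxyphenyl)-3,5,7-trimethoxy-8-(4-methoxybenzyl)-4H-chromen-4-one
Product: 19 8-p-hydroxybenzylquercetin, 2-(3,4-dihydroxyphenyl)-3,5,7-trihydroxy-8-(4-hydroxybenzyl)-4H-chromen-4-one
Conditions: BBr3 (15 equiv), CH2Cl2, −78 °C → rt; ice-water
Reagents that add atoms: none
Why: Lewis-acid ether cleavage, in which BBr3 binds each of the six methyl ethers (3, 5, 7, 3', 4' and 4'') and bromide removes the methyl group by SN2, while the absence of hot protic acid avoids a Wessely–Moser ring opening that would move the benzyl group from C8 to C6.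

**Compound list**
1 | 4-bromoanisole | COc1ccc(Br)cc1 | starting material
2 | 2-hydroxy-4,6-dimethoxybenzaldehyde | COc1cc(O)c(C=O)c(OC)c1 | starting material
3 | 4-methoxyphenylmagnesium bromide (not isolated) | COc1ccc([Mg]Br)cc1 | intermediate
4 | 2-[hydroxy(4-methoxyphenyl)methyl]-3,5-dimethoxyphenol (racemic) | COc1ccc(C(O)c2c(O)cc(OC)cc2OC)cc1 | intermediate
5 | 3,5-dimethoxy-2-(4-methoxybenzyl)phenol | COc1ccc(Cc2c(O)cc(OC)cc2OC)cc1 | intermediate
6 | 3,5-dimethoxy-2-(4-methoxybenzyl)phenyl isopropylcarbamate | COc1ccc(Cc2c(OC(=O)NC(C)C)cc(OC)cc2OC)cc1 | intermediate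
7 | 3,5-dimethoxy-2-(4-methoxybenzyl)phenyl N-(tert-butyldimethylsilyl)-N-isopropylcarbamate (not isolated) | COc1ccc(Cc2c(OC(=O)N(C(C)C)[Si](C)(C)C(C)(C)C)cc(OC)cc2OC)cc1 | intermediate
8 | 6-lithio derivative of 7, lithium between the carbamate oxygen and the methoxy group (not isolated) | COc1ccc(Cc2c(OC(=O)N(C(C)C)[Si](C)(C)C(C)(C)C)c([Li])c(OC)cc2OC)cc1 | intermediate
9 | 3,5-dimethoxy-2-(4-methoxybenzyl)-6-(trimethylsilyl)phenyl N-(tert-butyldimethylsilyl)-N-isopropylcarbamate (not isolated) | COc1ccc(Cc2c(OC(=O)N(C(C)C)[Si](C)(C)C(C)(C)C)c([Si](C)(C)C)c(OC)cc2OC)cc1 | intermediate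
10 | 3,5-dimethoxy-2-(4-methoxybenzyl)-6-(trimethylsilyl)phenyl isopropylcarbamate | COc1ccc(Cc2c(OC(=O)NC(C)C)c([Si](C)(C)C)c(OC)cc2OC)cc1 | intermediate
11 | 3,5-dimethoxy-2-(4-methoxybenzyl)-6-(trimethylsilyl)phenol (not isolated) | COc1ccc(Cc2c(O)c([Si](C)(C)C)c(OC)cc2OC)cc1 | intermediate
12 | 3,5-dimethoxy-2-(4-methoxybenzyl)-6-(trimethylsilyl)phenyl trifluoromethanesulfonate | COc1ccc(Cc2c(OC)cc(OC)c([Si](C)(C)C)c2OS(=O)(=O)C(F)(F)F)cc1 | intermediate
13 | methoxyacetic acid | COCC(=O)O | starting material
14 | 1,2-didehydro-3,5-dimethoxy-6-(4-methoxybenzyl)benzene, the C4a≡C8a aryne (not isolated) | COc1ccc(CC2=C(OC)C=C(OC)C#C2)cc1 | intermediate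
15 | 1-[2-hydroxy-4,6-dimethoxy-3-(4-methoxybenzyl)phenyl]-2-methoxyethan-1-one | COCC(=O)c1c(OC)cc(OC)c(Cc2ccc(OC)cc2)c1O | intermediate
16 | 3,4-dimethoxybenzoyl chloride | COc1ccc(C(=O)Cl)cc1OC | starting material
17 | 1-(3,4-dimethoxyphenyl)-3-[2-hydroxy-4,6-dimethoxy-3-(4-methoxybenzyl)phenyl]-2-methoxypropane-1,3-dione (racemic, enolisable, not isolated) | COC(C(=O)c1ccc(OC)c(OC)c1)C(=O)c1c(OC)cc(OC)c(Cc2ccc(OC)cc2)c1O | intermediate
18 | 2-(3,4-dimethoxyphenyl)-3,5,7-trimethoxy-8-(4-methoxybenzyl)-4H-chromen-4-one | COc1ccc(Cc2c(OC)cc(OC)c3c(=O)c(OC)c(-c4ccc(OC)c(OC)c4)oc23)cc1 | intermediate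
19 | 8-p-hydroxybenzylquercetin | O=c1c(O)c(-c2ccc(O)c(O)c2)oc2c(Cc3ccc(O)cc3)c(O)cc(O)c12 | target

**Count and risks**
Total steps: 8. Longest linear sequence: 8 steps (1 or 2 → 19).

1. Step 6.
- What may go wrong: the aryl anion at C4a may pick up a proton before it reaches the carbonyl. The proton could come from bifluoride, from unreacted acid, or from the α-CH2 of its own ester, and the result would be plain O-arylation. The bulk next to C8a may also slow the addition and let the aryne be consumed in other ways.
- Fallback: it sets out from 6 and rejoins the route at 15. Carbamate 6 is N-silylated and lithiated as in step 4, through 7 and 8, whose formation will have been proven by then. Aryllithium 8 is quenched with commercial N,2-dimethoxy-N-methylacetamide (Weinreb ketone synthesis) instead of TMSCl. Work-up should free the ketone and the N–H together to give 3,5-dimethoxy-2-(methoxyacetyl)-6-(4-methoxybenzyl)phenyl isopropylcarbamate F1. DBU/Et2NH in MeCN at 40 °C then removes the carbamate to give 15.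

2. Step 4.
- What may go wrong: deprotonation of the doubly benzylic CH2 (lateral lithiation) may compete with ring lithiation, followed by silylation or carbamoyl transfer at that carbon. An anionic ortho-Fries shift of the carbamoyl group may also occur on warming.
- Fallback: it sets out from 5 and rejoins at 12, bypassing steps 3–5. Amine-catalysed ortho-bromination (NBS, cat. i-Pr2NH, CH2Cl2, −78 → 0 °C) should give 2-bromo-3,5-dimethoxy-6-(4-methoxybenzyl)phenol F2. HN(SiMe3)2 in THF at 65 °C converts it into [2-bromo-3,5-dimethoxy-6-(4-methoxybenzyl)phenoxy]trimethylsilane F3. With n-BuLi in THF at −78 °C, bromine–lithium exchange is far faster than any C–H deprotonation and triggers the O-to-C silyl shift (retro-Brook rearrangement) to the lithium phenoxide of 11. Tf2O traps this phenoxide in the same flask as 12.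

3. Step 7.
- What may go wrong: aroylation may occur at oxygen instead of carbon, with incomplete acyl transfer at the crowded phenoxide. Acid may also cause loss or migration of the electron-rich benzyl group during cyclodehydration.
- Fallback: it sets out from 15 and rejoins at 18, with no strong acid. Claisen–Schmidt condensation of 15 with 3,4-dimethoxybenzaldehyde (KOH, EtOH, rt) should give (Z)-3-(3,4-dimethoxyphenyl)-1-[2-hydroxy-4,6-dimethoxy-3-(4-methoxybenzyl)phenyl]-2-methoxyprop-2-en-1-one F4. I2 (cat.) in DMSO at 120 °C closes ring C by oxa-Michael addition to 2-(3,4-dimethoxyphenyl)-3,5,7-trimethoxy-8-(4-methoxybenzyl)chroman-4-one F5 and dehydrogenates it in the same pot to 18.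

**Further compounds**
F1 | step 6 | 3,5-dimethoxy-2-(methoxyacetyl)-6-(4-methoxybenzyl)phenyl isopropylcarbamate | COCC(=O)c1c(OC)cc(OC)c(Cc2ccc(OC)cc2)c1OC(=O)NC(C)C
F2 | step 4 | 2-bromo-3,5-dimethoxy-6-(4-methoxybenzyl)phenol | COc1ccc(Cc2c(O)c(Br)c(OC)cc2OC)cc1
F3 | step 4 | [2-bromo-3,5-dimethoxy-6-(4-methoxybenzyl)phenoxy]trimethylsilane | COc1ccc(Cc2c(O[Si](C)(C)C)c(Br)c(OC)cc2OC)cc1
F4 | step 7 | (Z)-3-(3,4-dimethoxyphenyl)-1-[2-hydroxy-4,6-dimethoxy-3-(4-methoxybenzyl)phenyl]-2-methoxyprop-2-en-1-one | CO/C(=C\c1ccc(OC)c(OC)c1)C(=O)c1c(OC)cc(OC)c(Cc2ccc(OC)cc2)c1O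
F5 | step 7 | 2-(3,4-dimethoxyphenyl)-3,5,7-trimethoxy-8-(4-methoxybenzyl)chroman-4-one (racemic, C2/C3 diastereomers, both centres lost on dehydrogenation) | COc1ccc(Cc2c(OC)cc(OC)c3c2OC(c2ccc(OC)c(OC)c2)C(OC)C3=O)cc1
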